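**Retrosynthetic overview**

1. Numbering: butenolide O1, C2 (C=O), C3 (Me), C4, C5; side chain C1' (exocyclic CH) to C13' (CH2 on the furan). The butenolide is the only ring made and is closed last, by O1–C2 enol lactonisation of a 2-methyl-4-oxo-2-enoic acid. Its C2, C3 and C3-methyl come from ethyl pyruvate by aldol addition to the CH3 group (C4) of a methyl ketone, then dehydration.
2. Feature carrying the strategy: the only stereocentre, C2', bears a methyl group, lies β to C5 and is followed by the unbranched C3'–C4'–C5' chain. The C2'–C3' bond is therefore cut to (E)-pent-3-en-2-one (C4, C5, C1', C2', C2'-Me) and a primary alkylmetal at C3'.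
3. That alkylmetal is taken from the vinyl group (C3'=C4') of an achiral furyl tetraene by hydrozirconation and is added under chiral copper–phosphoramidite catalysis, which sets C2'.
4. Tetraene: geranyl acetate, terminal (E)-allylic oxidation, bromide, vinyl coupling (C4'–C5'), allylic chloride, copper-catalysed coupling with furan-3-ylmethylmagnesium chloride (C12'–C13').
5. Ring order: the furan is bought in; the butenolide ring is formed in the final step.

Key step: step 8

Assumption: the target SMILES is read as (2'S), (5Z), (6'E,10'E). The sense of induction of the phosphoramidite on this small acyclic enone is assumed to be settled in a test run, and the ligand antipode is taken if the (R)-ketone should form.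

**Route**

Step 1
Reactants: 1 geranyl acetate [(2E)-3,7-dimethylocta-2,6-dien-1-yl acetate]
Product: 2 (2E,6E)-8-hydroxy-3,7-dimethylocta-2,6-dien-1-yl acetate
Conditions: SeO2 (cat.), t-BuOOH, salicylic acid (cat.), CH2Cl2, rt
Reagents that add atoms: tert-butyl hydroperoxide, CC(C)(C)OO (terminal source of the new oxygen, relayed by selenium dioxide, O=[Se]=O)
Why: SeO2-catalysed allylic oxidation (ene reaction followed by [2,3]-sigmatropic shift) selects the electron-rich terminal trisubstituted alkene over the one deactivated by the allylic acetate and oxidises its (E)-methyl group, which fixes the later C6'=C7' geometry.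

Step 2
Reactants: 2 (2E,6E)-8-hydroxy-3,7-dimethylocta-2,6-dien-1-yl acetate
Product: 3 (2E,6E)-8-bromo-3,7-dimethylocta-2,6-dien-1-yl acetate
Conditions: CBr4, PPh3, CH2Cl2, −20 to 0 °C; used without storage
Reagents that add atoms: carbon tetrabromide, BrC(Br)(Br)Br
Why: Appel bromination of the primary allylic alcohol under neutral conditions proceeds by SN2 displacement of the alkoxyphosphonium ion, so that neither the acetate nor the (E)-alkene geometry is affected.

Step 3
Reactants: 3 (2E,6E)-8-bromo-3,7-dimethylocta-2,6-dien-1-yl acetate; 4 vinylmagnesium bromide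
Product: 5 (2E,6E)-3,7-dimethyldeca-2,6,9-trien-1-yl acetate
Conditions: CH2=CHMgBr, CuI (10 mol%), THF, −78 to −40 °C
Reagents that add atoms: none
Why: Copper-catalysed cross-coupling of the vinyl Grignard reagent with the primary allylic bromide forms the C8–C9 bond at the unhindered CH2 carbon (SN2 rather than SN2', the γ-carbon being more hindered), and at low temperature the bromide should be consumed far faster than the allylic acetate, whose partial cleavage would only anticipate step 4.

Step 4
Reactants: 5 (2E,6E)-3,7-dimethyldeca-2,6,9-trien-1-yl acetate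
Product: 6 (2E,6E)-3,7-dimethyldeca-2,6,9-trien-1-ol
Conditions: K2CO3, MeOH, rt
Reagents that add atoms: none
Why: Base-catalysed methanolysis (transesterification) removes the acetate and no other group in the skipped triene reacts.

Step 5
Reactants: 6 (2E,6E)-3,7-dimethyldeca-2,6,9-trien-1-ol
Product: 8 (2E,6E)-1-chloro-3,7-dimethyldeca-2,6,9-triene, via allylic mesylate 7 (not isolated)
Conditions: MsCl, LiCl, 2,4,6-collidine, DMF, 0 °C
Reagents that add atoms: lithium chloride, [Li+].[Cl-]
Why: Mesylation and in-situ SN2 displacement by chloride in DMF (allylic chlorination under non-acidic conditions) should give the primary allylic chloride without SN2' transposition or E/Z scrambling.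

Step 6
Reactants: 9 furan-3-ylmethanol
Product: 11 3-(chloromethyl)furan, via chlorosulfite ester 10 (not isolated)
Conditions: SOCl2, pyridine, Et2O, 0 °C; used as a solution without storage
Reagents that add atoms: thionyl chloride, O=S(Cl)Cl
Why: Chlorodehydroxylation through the chlorosulfite, with pyridine taking up HCl so that the acid-sensitive furan survives.

Step 7
Reactants: 11 3-(chloromethyl)furan; 8 (2E,6E)-1-chloro-3,7-dimethyldeca-2,6,9-triene
Product: 13 3-[(3E,7E)-4,8-dimethylundeca-3,7,10-trien-1-yl]furan, via furan-3-ylmethylmagnesium chloride 12 (not isolated)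
Conditions: Mg, THF, 0 °C (slow addition of 11); then 8, Li2CuCl4 (3 mol%), THF, 0 °C
Reagents that add atoms: none
Why: The furylmethyl Grignard reagent, formed by slow addition to magnesium to limit homocoupling, is transferred under Li2CuCl4 catalysis to the primary carbon of the allylic chloride (copper-catalysed sp3–sp3 Grignard cross-coupling, an established access to 3-(homoallyl)furans) without allylic transposition or loss of the (E)-geometry.

Step 8
Reactants: 13 3-[(3E,7E)-4,8-dimethylundeca-3,7,10-trien-1-yl]furan; 14 (E)-pent-3-en-2-one (freshly distilled)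
Product: 17 (4S,8E,12E)-15-(furan-3-yl)-4,8,12-trimethylpentadeca-8,12-dien-2-one, via alkylzirconocene chloride 15 (not isolated), via trimethylsilyl enol ether 16 (not isolated)
Conditions: Cp2Zr(H)Cl (0.95 equiv), CH2Cl2, rt; then (CuOTf)2·C6H6 (5 mol%), O,O'-(1,1'-binaphthalene-2,2'-diyl)-N,N-bis(1-phenylethyl)phosphoramidite (single stereoisomer, 10 mol%), 14 (1.5 equiv), TMSCl, Et2O, rt; then 1 M aq HCl, 0 °C, brief
Reagents that add atoms: none
Why: Cp2Zr(H)Cl adds its Zr–H bond across the only monosubstituted alkene of 13 (C10=C11) with zirconium on the terminal carbon, because the two trisubstituted alkenes and the furan react far more slowly and the primary alkylzirconium is the stable regioisomer; the slight deficit of hydride leaves none to reduce the enone. The primary alkyl group is then passed to the monovalent copper–phosphoramidite complex, the alkylcopper binds the enone as a π-complex, addition at the β-carbon gives a trivalent copper intermediate, and reductive elimination forms C4–C5 of 17 (C2'–C3' of the target), the enolate being trapped by TMSCl as 16 and hydrolysed on work-up. The closest known reaction type is the copper-catalysed asymmetric conjugate addition of alkylzirconocenes, generated in situ from terminal alkenes, to acyclic enones. No ring is closed in this step. The single new stereocentre (C4 of 17, C2' of the target) is controlled by the chiral phosphoramidite on copper, which distinguishes the two faces of the β-carbon of the geometrically pure (E)-enone; the ligand enantiomer is the one that delivers (S). The step needs 1,4- rather than 1,2-addition, secured by the soft alkylcopper and TMSCl, and chemoselective hydrometalation, secured by the steric difference between the vinyl group and the trisubstituted alkenes.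

Step 9
Reactants: 17 (4S,8E,12E)-15-(furan-3-yl)-4,8,12-trimethylpentadeca-8,12-dien-2-one; 18 ethyl pyruvate
Product: 20 ethyl (6S,10E,14E)-17-(furan-3-yl)-2-hydroxy-2,6,10,14-tetramethyl-4-oxoheptadeca-10,14-dienoate (both C2 epimers), via lithium enolate 19 (not isolated)
Conditions: LiN(i-Pr)2, THF, −78 °C; then 18, −78 °C; AcOH quench at −78 °C
Reagents that add atoms: none
Why: LiN(i-Pr)2 at −78 °C removes a proton from the methyl group and not from the β-branched methylene (kinetic enolate), and the enolate adds to the electrophilic ketone carbonyl of ethyl pyruvate (aldol addition); the new carbinol centre is formed unselectively and is removed in step 10, and the cold acetic acid quench forestalls retro-aldol cleavage.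

Step 10
Reactants: 20 ethyl (6S,10E,14E)-17-(furan-3-yl)-2-hydroxy-2,6,10,14-tetramethyl-4-oxoheptadeca-10,14-dienoate
Product: 22 ethyl (2E,6S,10E,14E)-17-(furan-3-yl)-2,6,10,14-tetramethyl-4-oxoheptadeca-2,10,14-trienoate, via tertiary mesylate 21 (not isolated)
Conditions: MsCl, Et3N (excess), CH2Cl2, 0 °C to rt
Reagents that add atoms: none
Why: Mesylation of the tertiary alcohol through sulfene and E1cB elimination via the ketone enolate (dehydration of the aldol) should give the conjugated 4-oxo-2-enoate, expected mainly as the (2E) isomer; any (2Z) isomer is carried on because both converge in step 12, and C6, β to the ketone, is not affected.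

Step 11
Reactants: 22 ethyl (2E,6S,10E,14E)-17-(furan-3-yl)-2,6,10,14-tetramethyl-4-oxoheptadeca-2,10,14-trienoate
Product: 23 (2E,6S,10E,14E)-17-(furan-3-yl)-2,6,10,14-tetramethyl-4-oxoheptadeca-2,10,14-trienoic acid
Conditions: LiOH·H2O (1.5 equiv), THF/H2O, 0 °C; then cold 1 M aq HCl to pH 3
Reagents that add atoms: lithium hydroxide, [Li+].[OH-] (its oxygen becomes the carboxyl OH)
Why: Saponification (acyl–oxygen cleavage by hydroxide) at 0 °C with a small excess of LiOH and immediate cold acidification should keep conjugate addition of hydroxide and retro-aldol cleavage slow, and C6 has no acidic hydrogen.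

Step 12
Reactants: 23 (2E,6S,10E,14E)-17-(furan-3-yl)-2,6,10,14-tetramethyl-4-oxoheptadeca-2,10,14-trienoic acid
Product: 26 (5Z)-5-[(2S,6E,10E)-13-(furan-3-yl)-2,6,10-trimethyltrideca-6,10-dien-1-ylidene]-3-methylfuran-2(5H)-one (target), via mixed acetic anhydride 24 (not isolated), via 5-acetoxybutenolide 25 (not isolated)
Conditions: Ac2O, NaOAc (cat.), PhMe, 80 °C
Reagents that add atoms: none
Why: Ac2O converts the acid into the mixed anhydride, whose C2=C3 geometry equilibrates by reversible conjugate addition of acetate (the isomerisation known from the conversion of mesaconic acid into citraconic anhydride); only the Z form closes, by 5-exo attack of the C4 ketone oxygen on the activated carboxyl, to the pseudo-ester 25, and loss of acetic acid across C5–C1' of the ring numbering completes the enol lactonisation, the (Z)-ylidene being favoured because the C2' substituent then lies beside the ring oxygen and away from C4–H, while C2' should stay untouched under these weakly basic conditions.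

**Compound list**

1 | geranyl acetate, (2E)-3,7-dimethylocta-2,6-dien-1-yl acetate | CC(C)=CCC/C(C)=C/COC(C)=O | starting material
2 | (2E,6E)-8-hydroxy-3,7-dimethylocta-2,6-dien-1-yl acetate | OC/C(C)=C/CC/C(C)=C/COC(C)=O | intermediate
3 | (2E,6E)-8-bromo-3,7-dimethylocta-2,6-dien-1-yl acetate | BrC/C(C)=C/CC/C(C)=C/COC(C)=O | intermediate
4 | vinylmagnesium bromide | C=C[Mg]Br | starting material
5 | (2E,6E)-3,7-dimethyldeca-2,6,9-trien-1-yl acetate | C=CC/C(C)=C/CC/C(C)=C/COC(C)=O | intermediate
6 | (2E,6E)-3,7-dimethyldeca-2,6,9-trien-1-ol | C=CC/C(C)=C/CC/C(C)=C/CO | intermediate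
7 | (2E,6E)-3,7-dimethyldeca-2,6,9-trien-1-yl methanesulfonate | C=CC/C(C)=C/CC/C(C)=C/COS(C)(=O)=O | intermediate
8 | (2E,6E)-1-chloro-3,7-dimethyldeca-2,6,9-triene | C=CC/C(C)=C/CC/C(C)=C/CCl | intermediate
9 | furan-3-ylmethanol | OCc1ccoc1 | starting material
10 | furan-3-ylmethyl chlorosulfite | O=S(Cl)OCc1ccoc1 | intermediate
11 | 3-(chloromethyl)furan | ClCc1ccoc1 | intermediate
12 | furan-3-ylmethylmagnesium chloride | Cl[Mg]Cc1ccoc1 | intermediate
13 | 3-[(3E,7E)-4,8-dimethylundeca-3,7,10-trien-1-yl]furan | C=CC/C(C)=C/CC/C(C)=C/CCc1ccoc1 | intermediate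
14 | (E)-pent-3-en-2-one | C/C=C/C(C)=O | starting material
15 | chlorobis(cyclopentadienyl)[(4E,8E)-11-(furan-3-yl)-4,8-dimethylundeca-4,8-dien-1-yl]zirconium | Cl[Zr](CCC/C(C)=C/CC/C(C)=C/CCc1ccoc1)(C1C=CC=C1)C1C=CC=C1 | intermediate
16 | trimethyl{[(4S,8E,12E)-15-(furan-3-yl)-4,8,12-trimethylpentadeca-2,8,12-trien-2-yl]oxy}silane (enol ether geometry not defined) | CC(O[Si](C)(C)C)=C[C@@H](C)CCC/C(C)=C/CC/C(C)=C/CCc1ccoc1 | intermediate
17 | (4S,8E,12E)-15-(furan-3-yl)-4,8,12-trimethylpentadeca-8,12-dien-2-one | CC(=O)C[C@@H](C)CCC/C(C)=C/CC/C(C)=C/CCc1ccoc1 | intermediate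
18 | ethyl pyruvate | CCOC(=O)C(C)=O | starting material
19 | lithium (4S,8E,12E)-15-(furan-3-yl)-4,8,12-trimethylpentadeca-1,8,12-trien-2-olate | [Li]OC(=C)C[C@@H](C)CCC/C(C)=C/CC/C(C)=C/CCc1ccoc1 | intermediate
20 | ethyl (6S,10E,14E)-17-(furan-3-yl)-2-hydroxy-2,6,10,14-tetramethyl-4-oxoheptadeca-10,14-dienoate (both C2 epimers) | CCOC(=O)C(C)(O)CC(=O)C[C@@H](C)CCC/C(C)=C/CC/C(C)=C/CCc1ccoc1 | intermediate
21 | ethyl (6S,10E,14E)-17-(furan-3-yl)-2-(methanesulfonyloxy)-2,6,10,14-tetramethyl-4-oxoheptadeca-10,14-dienoate | CCOC(=O)C(C)(OS(C)(=O)=O)CC(=O)C[C@@H](C)CCC/C(C)=C/CC/C(C)=C/CCc1ccoc1 | intermediate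
22 | ethyl (2E,6S,10E,14E)-17-(furan-3-yl)-2,6,10,14-tetramethyl-4-oxoheptadeca-2,10,14-trienoate | CCOC(=O)/C(C)=C/C(=O)C[C@@H](C)CCC/C(C)=C/CC/C(C)=C/CCc1ccoc1 | intermediate
23 | (2E,6S,10E,14E)-17-(furan-3-yl)-2,6,10,14-tetramethyl-4-oxoheptadeca-2,10,14-trienoic acid | OC(=O)/C(C)=C/C(=O)C[C@@H](C)CCC/C(C)=C/CC/C(C)=C/CCc1ccoc1 | intermediate
24 | acetic (2E,6S,10E,14E)-17-(furan-3-yl)-2,6,10,14-tetramethyl-4-oxoheptadeca-2,10,14-trienoic anhydride | CC(=O)OC(=O)/C(C)=C/C(=O)C[C@@H](C)CCC/C(C)=C/CC/C(C)=C/CCc1ccoc1 | intermediate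
25 | 2-[(2S,6E,10E)-13-(furan-3-yl)-2,6,10-trimethyltrideca-6,10-dien-1-yl]-4-methyl-5-oxo-2,5-dihydrofuran-2-yl acetate (both ring C2 epimers) | CC(=O)OC1(C[C@@H](C)CCC/C(C)=C/CC/C(C)=C/CCc2ccoc2)OC(=O)C(C)=C1 | intermediate
26 | (5Z)-5-[(2S,6E,10E)-13-(furan-3-yl)-2,6,10-trimethyltrideca-6,10-dien-1-ylidene]-3-methylfuran-2(5H)-one | CC1=C/C(=C/[C@@H](C)CCC/C(C)=C/CC/C(C)=C/CCc2ccoc2)OC1=O | target

**Step count**

Total: 12 steps. Longest linear sequence: 11 steps (geranyl acetate 1 to target 26 through steps 1–5 and 7–12; step 6 is the side branch).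

**Steps most likely to fail**

Step 8. Facial discrimination at the β-carbon of a small acyclic enone may be insufficient, which would erode enantiomeric purity. Transmetalation may be slow, so that the alkylzirconium is lost by protonolysis. Residual zirconium hydride may reduce the enone. Fallback (sets out from 13, returns at 17): the two β-substituents exchange roles, so that methyl is the nucleophile. Hydrozirconation of 13 as before (through 15) is followed by CO insertion (1 atm) to the acylzirconocene chloride F1. Protonolysis with dilute HCl gives the one-carbon-longer aldehyde (5E,9E)-12-(furan-3-yl)-5,9-dimethyldodeca-5,9-dienal F2. Wittig olefination with 1-(triphenylphosphoranylidene)propan-2-one gives the (E)-enone (3E,8E,12E)-15-(furan-3-yl)-8,12-dimethylpentadeca-3,8,12-trien-2-one F3. Asymmetric conjugate addition of MeMgBr (CuBr·SMe2, a Josiphos-type ferrocenyl diphosphine of the enantiomer leading to (S), t-BuOMe, −75 °C) then gives 17.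

Step 12. The E-to-Z isomerisation of the enone unit may be incomplete under the anhydride conditions, so that ring closure stalls. Prolonged heating with base could epimerise C2' by deprotonation to the furanolate. Some (E)-ylidene may persist. Fallback (sets out from 23, returns at 26): isomerisation and dehydration are separated. Irradiation of 23 (365 nm, MeCN, rt) isomerises the enone photochemically, and the Z acid should close spontaneously to the pseudo-acid 5-[(2S,6E,10E)-13-(furan-3-yl)-2,6,10-trimethyltrideca-6,10-dien-1-yl]-5-hydroxy-3-methylfuran-2(5H)-one F8. Acetylation and elimination in the cold (Ac2O, Et3N, DMAP cat., CH2Cl2, 0 °C), through 25, then give 26.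

Step 11. Hydroxide may add in conjugate fashion to the ene-keto ester, and the hydrate may undergo retro-aldol cleavage faster than the ester is hydrolysed. Fallback (sets out from 17, returns at 23): the carboxyl group is carried as an allyl ester and released without hydroxide. Allyl pyruvate F4 is made from pyruvic acid and allyl alcohol (TsOH cat., benzene, water removal). The lithium enolate 19 is added to it as in step 9 to give allyl (6S,10E,14E)-17-(furan-3-yl)-2-hydroxy-2,6,10,14-tetramethyl-4-oxoheptadeca-10,14-dienoate F5. MsCl/Et3N converts this through the tertiary mesylate F6 into allyl (2E,6S,10E,14E)-17-(furan-3-yl)-2,6,10,14-tetramethyl-4-oxoheptadeca-2,10,14-trienoate F7. Allyl transfer with Pd(PPh3)4 (zerovalent palladium) and sodium 2-ethylhexanoate in EtOAc at rt, then mild acidification, gives 23.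

**Further compounds**

F1 | step 8 | chlorobis(cyclopentadienyl)[(5E,9E)-12-(furan-3-yl)-5,9-dimethyldodeca-5,9-dienoyl]zirconium | O=C(CCC/C(C)=C/CC/C(C)=C/CCc1ccoc1)[Zr](Cl)(C1C=CC=C1)C1C=CC=C1
F2 | step 8 | (5E,9E)-12-(furan-3-yl)-5,9-dimethyldodeca-5,9-dienal | O=CCCC/C(C)=C/CC/C(C)=C/CCc1ccoc1
F3 | step 8 | (3E,8E,12E)-15-(furan-3-yl)-8,12-dimethylpentadeca-3,8,12-trien-2-one | CC(=O)/C=C/CCC/C(C)=C/CC/C(C)=C/CCc1ccoc1
F4 | step 11 | allyl pyruvate (prop-2-en-1-yl 2-oxopropanoate) | C=CCOC(=O)C(C)=O
F5 | step 11 | allyl (6S,10E,14E)-17-(furan-3-yl)-2-hydroxy-2,6,10,14-tetramethyl-4-oxoheptadeca-10,14-dienoate | C=CCOC(=O)C(C)(O)CC(=O)C[C@@H](C)CCC/C(C)=C/CC/C(C)=C/CCc1ccoc1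
F6 | step 11 | allyl (6S,10E,14E)-17-(furan-3-yl)-2-(methanesulfonyloxy)-2,6,10,14-tetramethyl-4-oxoheptadeca-10,14-dienoate | C=CCOC(=O)C(C)(OS(C)(=O)=O)CC(=O)C[C@@H](C)CCC/C(C)=C/CC/C(C)=C/CCc1ccoc1
F7 | step 11 | allyl (2E,6S,10E,14E)-17-(furan-3-yl)-2,6,10,14-tetramethyl-4-oxoheptadeca-2,10,14-trienoate | C=CCOC(=O)/C(C)=C/C(=O)C[C@@H](C)CCC/C(C)=C/CC/C(C)=C/CCc1ccoc1
F8 | step 12 | 5-[(2S,6E,10E)-13-(furan-3-yl)-2,6,10-trimethyltrideca-6,10-dien-1-yl]-5-hydroxy-3-methylfuran-2(5H)-one | CC1=CC(O)(C[C@@H](C)CCC/C(C)=C/CC/C(C)=C/CCc2ccoc2)OC1=O
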